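Late in the green run the target is still climbing, from 25.2 % at 12.0 min to 29.5 % at 15.0 min, while the other capture product wanders around one level from the first reading on. We therefore treat that small product as a finished burst and the target as the large curve. The readings of the other capture product average 1.32 %, and dividing by the 3.5 equiv of second nucleophile charged gives 0.376 %: this is the capture share, the part of the charged second nucleophile that ends as other capture product.

in all of them: substrate 0.64 M

| flask | first nucleophile | second nucleophile | remark | time |
|---|---|---|---|---|
| green | 1 equiv | 3.5 equiv | run made earlier |  |
| flask | 1.00 equiv | 2.50 equiv |  | 20 min |

- green (time / min: target / %, other capture product / %): 2.50: 7.1, 1.0; 5.00: 12.4, 1.3; 8.00: 18.6, 1.7; 10.0: 22.3, 1.0; 12.0: 25.2, 1.4; 15.0: 29.5, 1.5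

(scatter of a reading: 0.3 percentage points)

- ratio of target to other capture product at 20 s
- ratio of target to other capture product at 20 min
- which of target and other capture product there is more of at 20 min



For the new flask we assume that the burst scales with the charge of second nucleophile and that the target curve carries over from the green run. The capture share then puts the plateau at 0.940 %. The target starts with a slope of 0.0284 /min as a fraction of the substrate charged, and by the end of the green run the slope has bent to 0.0143 /min, about half of the starting slope. The straight start crosses the plateau at 19.9 s, close to the early time asked, so our ratio there is 1.01 if the burst is complete and higher if it is not. A second-order curve through the last reading, with constant 0.0279 /min, reaches 35.8 % at 20 min, far above the plateau, which gives a ratio of 38.1.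

The forecast gives 1 at 20 s, 33 at 20 min and target in the lead, reading the small product as “a fast burst or small equilibrium”. Its late ratio lies below ours.

The flask gives ratios of 2.50 at 20 s and 36.9 at 20 min, with target ahead.

    substrate ⇌ intermediate (K = 0.0140, k = 0.00277 /s)
    first nucleophile + intermediate → target (k = 0.0789 /M/s)
    second nucleophile + intermediate → other capture product (k = 0.0165 /M/s)
    substrate + intermediate → side product (k = 0.0275 /M/s)
    second nucleophile → decomposed reagent (k = 0.0244 /s)
    second nucleophile → decomposition product (k = 5.86 × 10⁻⁶ /s)

The flask holds 35.1 % of target and 0.949 % of other capture product at 20 min, a capture share of 0.380 % against the 0.376 % read from the green run. The neighbouring flask, with 0.400 equiv of first nucleophile, has the same charge of second nucleophile, so the capture share again gives 0.940 %. That neighbour holds more, 1.06 %, a capture share of 0.424 %, beside 16.5 % of target, and its ratio at 20 min is 15.6.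

(The runs were generated by integration for an exercise, noise included.)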